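Start from the amounts in the north flask: 0.20 M of substrate, but 20 µM of free enzyme and 24 µM of impurity, so impurity exceeds free enzyme by 4.00 µM.

| flask | substrate | free enzyme | impurity | temperature | remark | time |
|---|---|---|---|---|---|---|
| north | 0.20 M | 20 µM | 24 µM | 37 °C | the very flask that is asked about, followed so far |  |
| south | 0.20 M | 20 µM | 36 µM | 37 °C | run made earlier |  |
| flask | 0.20 M | 20 µM | 24 µM | 37 °C |  | 1.0 h |

| run | time / min | target / % |
|---|---|---|
| north | 3.00 | 9.1 |
| north | 10.0 | 10.6 |
| north | 15.0 | 9.2 |
| north | 25.0 | 8.6 |
| north | 40.0 | 9.0 |
| north | 50.0 | 9.5 |
| south | 0.667 | 5.8 |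
| south | 1.00 | 4.6 |
| south | 2.00 | 4.3 |
| south | 3.00 | 4.6 |
| south | 5.00 | 4.6 |
| south | 8.00 | 4.7 |

(each reading ± 0.5 percentage points)

- the volume of additions can be left aside
- the numbers in the tables scatter with a standard deviation of 0.5 percentage points
- the earlier runs do not show what temperature does; that part of a forecast is a guess
- a reading or a percentage of target counts all its forms, free or not

- dawn: change nothing and wait 20 min more
- dusk: at 1.0 h raise the temperature by 15 K, then wait 20 min
- noon: at 1.0 h add substrate, 50.0% of the amount charged, then wait 20 min
- winter: at 1.0 h add free enzyme, 100% of the amount charged, then wait 20 min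

- target, in percent of the substrate first charged, at 1.0 h
- the option that brings most further target ("none" if no option brings more than 2 percentage points) (dawn / dusk / noon / winter / none)
- target present, in percent of the substrate first charged, after dusk
- target present, in percent of the substrate first charged, after noon

You see target rise within minutes and then stay flat. The north plateau, a mean of 9.33%, is 18.7 mM of target, far above the enzyme charged. So the enzyme turned over many times and then stopped, with about 90.7% of the substrate unused.

My own reckoning treats this as a race. Free enzyme makes target at a rate proportional to its amount, and impurity destroys it one to one at a rate proportional to its amount times the impurity's. Divide the two rates and free enzyme cancels: while substrate stays near its charge, each equal fractional loss of impurity brings equal target. Hence plateau = Y × ln(impurity charged / impurity left), where Y is the yield per e-fold of impurity, a selectivity factor between turnover and death. While impurity exceeds enzyme, impurity left is the difference of the charges.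

The south run gives the logarithm 0.811. Its last five readings average 4.56%, so Y reads 5.62%. For the north flask the logarithm is 1.79, which predicts 10.1%, somewhat above the 9.33% read directly; I would commit to the flask's own plateau at 1.0 h.

The north readings are flat from 3.00 min, well before that time, so I expect waiting and more substrate to add nothing; heating is a guess. Winter's 20.0 µM of fresh enzyme exceeds the 4.00 µM of impurity reckoned left, which makes impurity the limiting reagent.

The forecast says 9.3% now, 9.3% after dusk, 9.3% after noon, and chooses winter: “Fresh enzyme outnumbers the leftover impurity”.

The simulation gives 9.55% now, 9.55% after dusk and 9.55% after noon, and winter brings 75 percentage points.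

    free enzyme → unfolded enzyme (k = 0.00874 min⁻¹, Ea = 196 kJ mol⁻¹)
    crystals ⇌ target, rate k2*(cs2 - [target]) while solid is left; crystals form when [target] > cs2 (solubility = 0.0540 M, k = 4.06 min⁻¹)
    free enzyme + impurity → spent catalyst (k = 4.92 × 10⁵ L mol⁻¹ min⁻¹, Ea = 38.0 kJ mol⁻¹)
    complex ⇌ free enzyme + target (K = 0.510 M, k = 8630 min⁻¹, Ea = 50.0 kJ mol⁻¹, ΔH = −5.00 kJ mol⁻¹)
    substrate + free enzyme ⇌ complex (K = 3.40 L mol⁻¹, k = 17500 L mol⁻¹ s⁻¹, Ea = 11.0 kJ mol⁻¹, ΔH = −48.0 kJ mol⁻¹)
    (constants at 37 °C)

In the north flask 17% of the impurity remains, and the reckoned 10.1% stands 0.55 points above the result. A run whose target lay far from Y times its logarithm would undercut the forecast's grounds, and the neighbour with 41.0 µM of impurity is such a test. Its logarithm is 0.669, so Y predicts 3.76%. That neighbour flask gives 3.76%, with 51% of its impurity left.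

The readings were computed with made-up constants; noise was put on by code.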